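**Retrosynthetic overview**
- Cut the bond between C2 of ring C and ring B: a chromone-2-carboxylic acid plus (3,4,5-trimethoxyphenyl)boronic acid, joined with loss of CO (proposed decarbonylative Suzuki–Miyaura coupling).
- The acid comes from its ethyl ester by hydrolysis.
- Ring C (the pyranone) is built by Claisen condensation and cyclodehydration of a 2-hydroxyacetophenone with diethyl oxalate.
- Ring order: ring A is bought with both methoxy groups in place, ring C is closed in step 1, ring B is attached last.

Assumption: the target has no stereocentre, stereogenic axis or stereogenic double bond, so "single enantiomer" is taken to mean the one achiral compound drawn.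

**Route**

Step 1
Reactants: 1 1-(2-hydroxy-4,5-dimethoxyphenyl)ethan-1-one; 2 diethyl oxalate
Product: 4 ethyl 6,7-dimethoxy-4-oxo-4H-chromene-2-carboxylate, via diketo ester 3 (not isolated)
Conditions: NaOEt (3 equiv), 2 (2 equiv), EtOH, 0 °C to reflux, 2 h; then HCl in EtOH to pH 1, reflux, 1 h
Reagents that add atoms: none
Why: Crossed Claisen condensation of the methyl ketone enolate with non-enolisable diethyl oxalate gives the 2,4-diketo ester, and acid-catalysed cyclodehydration by the ortho phenol closes the pyranone; no stereocentre is formed.

Step 2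
Reactants: 4 ethyl 6,7-dimethoxy-4-oxo-4H-chromene-2-carboxylate
Product: 5 6,7-dimethoxy-4-oxo-4H-chromene-2-carboxylic acid
Conditions: 6 M aq. HCl/AcOH (1:2), 100 °C, 3 h; cool, dilute with water, filter
Reagents that add atoms: water, O
Why: Acid-catalysed ester hydrolysis; hot HCl leaves aryl methyl ethers and the pyranone intact and avoids hydroxide attack at C2, which can open the ring; no stereocentre is formed.

Step 3
Reactants: 5 6,7-dimethoxy-4-oxo-4H-chromene-2-carboxylic acid; 6 (3,4,5-trimethoxyphenyl)boronic acid; 7 pivalic anhydride
Product: 9 prosogerin C (6,7-dimethoxy-2-(3,4,5-trimethoxyphenyl)-4H-chromen-4-one), via mixed anhydride 8 (not isolated)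
Conditions: Pd(OAc)2 (5 mol%), 1,4-bis(diphenylphosphino)butane (10 mol%), 6 (2.0 equiv), 7 (1.5 equiv), Et3N (1.75 equiv), dioxane, 160 °C, 15 h, argon
Reagents that add atoms: none
Why: Proposed new method: pivalic anhydride 7 converts acid 5 in the flask into mixed anhydride 8; zerovalent palladium (formed from Pd(OAc)2 and the bisphosphine) adds oxidatively into the C(acyl)–O bond on the chromone side, which is less hindered and more electron-poor than the pivaloyl side; CO is extruded at 160 °C, favoured because the palladium then sits on an sp2 carbon that bears the ring oxygen and has no β-hydrogen able to eliminate; transmetalation with boronic acid 6 and C–C reductive elimination form the C2–aryl bond that joins ring C to ring B; the closest known reaction type is the palladium-catalysed decarbonylative Suzuki–Miyaura coupling of benzoic and heteroaromatic carboxylic acids activated as pivalic mixed anhydrides, which to my knowledge has not been shown for a chromone-2-carboxylic acid (a β-oxygenated enone acid); no stereocentre is formed.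

**Compound list**

1 | 1-(2-hydroxy-4,5-dimethoxyphenyl)ethan-1-one | CC(=O)c1cc(OC)c(OC)cc1O | starting material
2 | diethyl oxalate | CCOC(=O)C(=O)OCC | starting material
3 | ethyl 4-(2-hydroxy-4,5-dimethoxyphenyl)-2,4-dioxobutanoate (diketo ester) | CCOC(=O)C(=O)CC(=O)c1cc(OC)c(OC)cc1O | intermediate
4 | ethyl 6,7-dimethoxy-4-oxo-4H-chromene-2-carboxylate | CCOC(=O)c1cc(=O)c2cc(OC)c(OC)cc2o1 | intermediate
5 | 6,7-dimethoxy-4-oxo-4H-chromene-2-carboxylic acid | OC(=O)c1cc(=O)c2cc(OC)c(OC)cc2o1 | intermediate
6 | (3,4,5-trimethoxyphenyl)boronic acid | COc1cc(B(O)O)cc(OC)c1OC | starting material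
7 | pivalic anhydride | CC(C)(C)C(=O)OC(=O)C(C)(C)C | starting material
8 | 6,7-dimethoxy-4-oxo-4H-chromene-2-carboxylic pivalic anhydride (mixed anhydride) | CC(C)(C)C(=O)OC(=O)c1cc(=O)c2cc(OC)c(OC)cc2o1 | intermediate
9 | prosogerin C (6,7-dimethoxy-2-(3,4,5-trimethoxyphenyl)-4H-chromen-4-one) | COc1cc2oc(-c3cc(OC)c(OC)c(OC)c3)cc(=O)c2cc1OC | target

**Summary**

Total step count: 3. Longest linear sequence: 3 steps (1 to 4 to 5 to 9).

Steps most likely to fail, most risky first:

Step 3 (the proposed new coupling). Likely failure modes are slow CO loss, giving the 2-aroylchromone ketone instead, and protodeboronation of the electron-rich boronic acid 6. The fallback uses known chemistry only; it sets out from 1 and comes back to the route at 9. Claisen–Schmidt condensation of 1 with 3,4,5-trimethoxybenzaldehyde (COc1cc(C=O)cc(OC)c1OC; KOH, EtOH, room temperature) gives the chalcone (E)-1-(2-hydroxy-4,5-dimethoxyphenyl)-3-(3,4,5-trimethoxyphenyl)prop-2-en-1-one F3. Oxidative cyclisation of this 2'-hydroxychalcone with catalytic I2 in DMSO at 130 °C (oxa-Michael closure, then dehydrogenation) gives 9. Here ring B is brought in as an aldehyde and ring C is closed last, in place of a cross-coupling on a finished chromone.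

Step 1 (Claisen condensation and cyclisation). Likely failure modes are incomplete condensation of the poorly soluble phenoxide enolate and ester scrambling. The fallback sets out from 1 and comes back to the route at 3. O-Acylation of the phenol of 1 with ethyl chlorooxoacetate (CCOC(=O)C(=O)Cl; pyridine, CH2Cl2, 0 °C) gives 2-acetyl-4,5-dimethoxyphenyl ethyl oxalate F1. KOtBu (2 equiv) in THF at 0 °C then moves the oxalyl group from oxygen to carbon through the ketone enolate (Baker–Venkataraman rearrangement) to give diketo ester 3, which is closed to 4 with HCl in EtOH as in step 1. The C–C bond is thus made intramolecularly instead of by an intermolecular Claisen condensation.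

Step 2 (ester hydrolysis). Likely failure modes are sluggish hydrolysis of the poorly soluble ester and partial opening of the pyranone. The fallback sets out from 1 and comes back to the route at 5. Claisen condensation of 1 with di-tert-butyl oxalate (CC(C)(C)OC(=O)C(=O)OC(C)(C)C; LiN(SiMe3)2, 3 equiv, THF, −78 °C to room temperature) gives tert-butyl 4-(2-hydroxy-4,5-dimethoxyphenyl)-2,4-dioxobutanoate F2. TFA/CH2Cl2 (1:1) at 40 °C then closes the pyranone and cleaves the tert-butyl ester as 2-methylpropene in the same operation, giving 5. The change is in the ester used: it is unmasked by acidolysis, with no aqueous hydrolysis at all.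

**Further compounds**

F1 | step 1 | 2-acetyl-4,5-dimethoxyphenyl ethyl oxalate | CCOC(=O)C(=O)Oc1cc(OC)c(OC)cc1C(C)=O
F2 | step 2 | tert-butyl 4-(2-hydroxy-4,5-dimethoxyphenyl)-2,4-dioxobutanoate | CC(C)(C)OC(=O)C(=O)CC(=O)c1cc(OC)c(OC)cc1O
F3 | step 3 | (E)-1-(2-hydroxy-4,5-dimethoxyphenyl)-3-(3,4,5-trimethoxyphenyl)prop-2-en-1-one | COc1cc(/C=C/C(=O)c2cc(OC)c(OC)cc2O)cc(OC)c1OC
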